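Assumption: flavan locants are used for both halves; unprimed locants belong to unit A (bridged through C8), primed locants to unit B (bridged through C6').

Design remarks (corrections and improvements):
- Descriptor check: opening (S)-styrene oxide at CH2 breaks no bond at the stereocentre. The label becomes R only because the CIP ranking changes. SN2 ring closure with inversion then gives S at C2 and C2', as in the target.
- The key-step product has two extra stereogenic carbons (the CH–SO2Ph carbons). It is therefore a mixture of diastereomers that converge when the sulfonyl groups are removed.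
- Dimerising one salicylaldehyde cannot give the unsymmetrical 8,6'-bridge selectively: in 2,4-dihydroxy-6-methoxybenzaldehyde derivatives the reactive ring carbon is C3 (future C8), not C5 (future C6'). Unit B is therefore built from a second aldehyde, 2,4,6-trihydroxybenzaldehyde. Its formyl carbon becomes the bridge, and its remaining chelated phenol (future O5') later directs the second formyl group. The precursor keeps its skeleton and its benzyl/allyl pattern.
- Sulfur is introduced under neutral conditions (PhSSPh/n-Bu3P), so no free benzyl cation forms. It is oxidised with molybdate/H2O2, which spares the allyl ethers.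

Structural features

The target consists of two (2S)-7-hydroxy-5-methoxyflavan units joined by a single CH2 group that runs from C8 of unit A to C6' of unit B. Each unit is a benzene ring carrying oxygen at C5, C7 and C8a, fused to a dihydropyran ring (O1, C2, C3, C4) whose C2 bears a phenyl group. The only stereocentres, C2 and C2', are both S, lie in different units far from each other, and cannot be set by relay from one to the other. Fragile parts are the two benzylic C2–O ether bonds (ionisation in acid, hydrogenolysis), the very electron-rich diarylmethane (oxidation, acid-induced cleavage of the bridge) and the two free phenols. The real difficulty is positional and not stereochemical: the bridge is unsymmetrical, and on each arene three oxygens must end as methyl ether (O5), free phenol (O7) and ring oxygen (O8a). In addition, C4 and C4' are benzylic carbons flanked by two ortho oxygens, a position that does not tolerate a halide or a metal. The key step uses the C3–C4 and C3'–C4' bonds of the two pyran rings: C4 is a methylene on C4a that can be made nucleophilic as a sulfonyl carbanion, and the C3–C2(O)–phenyl fragment is the skeleton of ring-opened styrene oxide, so both stereocentres can be taken from one commercial epoxide.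

Logic of the disconnections

22 from 21. The two O–benzyl bonds on O7 and O7' are cut last. These phenols must stay masked while the pyran rings are closed, and a benzyl group comes off without acid or base. The forward step must cleave two primary benzyl ethers and leave the two cyclic benzylic C2–O bonds alone.

21 from 20. The O1–C2 and O1'–C2' bonds are cut. This opens both heterocycles and reduces the stereochemical problem to two acyclic secondary carbinols. The forward closure is an SN2 etherification with inversion, so 20 must carry (R)-carbinols, O8a and O8a' must be the only free phenols, and nothing may ionise the benzylic alcohols.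

20 from 19, and 19 from 18. The O–allyl bonds on O8a and O8a' are restored, then a phenylsulfonyl group is put back on C4 and on C4'. The allyl groups stop the phenols next to the carbanion site from expelling sulfinate, and the sulfonyl groups make C4 and C4' nucleophilic. The forward steps must cleave two C–S bonds reductively without touching allyl, benzyl or carbinol, and then remove allyl without touching benzyl.

18 from 15 and 16. The C3–C4 and C3'–C4' bonds are cut. Both stereocentres leave the large fragment and are found in two equivalents of 16, so 15 is achiral. The forward step needs two hindered benzylic carbanions to attack only the CH2 end of 16.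

15 from 14, 13 and 12. The S–O bonds, then the C–S bonds, then the benzylic C–H bonds are removed in turn, so both side arms become formyl groups. Aldehydes are the form in which a one-carbon unit is most easily placed on these arenes. Sulfur must then be introduced without a free ortho,ortho-dioxygenated benzyl cation and oxidised without touching the allyl groups.

12 from 11 and 10. The O5'–CH3 bond and then the C4a'–CHO bond are cut. With O5' free and C6' already substituted, C4a' is the only ortho position of that phenol, so the formyl group can be placed there and not on C8'. This demands an ortho-specific formylation.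

10 from 4 and 7. The bond between C8 and the bridge carbon is cut, and the bridge carbon stays with unit B as a formyl group. The molecule falls into two benzaldehydes of similar size, each with its oxygen pattern already set. Forward, an aryl anion at C8 must be made from 4 in the presence of its own formyl group, and the diaryl carbinol must be deoxygenated.

4 from 3, 2 and 1. The O8a–allyl, C8–I and O7–benzyl bonds are cut in turn. All three operations rely on the hydrogen bond between O8a–H and the formyl group in 1: it leaves O7 as the reactive phenol, then directs the halogen to C8, and is alkylated last.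

7 from 6 and 5. The O7'–benzyl and O8a'–allyl bonds are cut. Compound 5 is symmetric: its one phenol para to the formyl group is alkylated first, and the two remaining phenols are equivalent, so only mono- versus bis-alkylation has to be controlled.

Other disconnections considered

Alternative 1: The cut is at both C2–phenyl bonds.
- Forward key step: the methylene-bridged bis-chromone A1 would add two molecules of phenylboronic acid A2 in an enantioselective 1,4-addition to give the (2S,2'S)-bis-flavanone A3. Suitable catalysts are Pd(OCOCF3)2 with a chiral pyridine–oxazoline ligand, or a rhodium–diene complex made from [Rh(C2H4)2Cl]2. Both C4 carbonyl groups and the MOM groups would then be removed to reach 22.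
- In favour: both stereocentres come from a catalyst, either enantiomer is accessible, and no inversion step is needed. The pyran oxygen is already in place, so O8a never has to be told apart from O7 by protecting groups. On this point the alternative is better than the chosen plan.
- Against: 5-alkoxychromones are electron-rich, peri-hindered acceptors. Two independent additions turn any shortfall in selectivity into a (2S,2'R) diastereomer that would be hard to separate. Flavanones can lose configuration by retro-oxa-Michael ring opening under basic coupling conditions. Two carbonyl groups must then be deleted next to an acid-sensitive diarylmethane.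
- Comparison: structurally, A1 needs the same unsymmetrical diarylmethane as 12, so the hard positional problem is not eased. Mechanistically, catalyst control over two remote centres competes with chiral-pool centres whose integrity rests on two SN2 events. Step economy is about equal.

Alternative 2: The cut goes through the arene of unit B at C6'–C7' and C4a'–C5'.
- Forward key step: heating the ring-fused cyclobutenone A4 with the methoxyalkyne A5 would start a cascade of 4π ring opening, [2+2] addition, a second 4π opening and 6π closure. It would build the whole arene of unit B and give the 7-O-benzyl compound A6. One hydrogenolysis would then give 22.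
- In favour: the position of the bridge between OH and OMe on unit B is fixed by the cascade. On this point the alternative is better than the chosen plan, which spends steps 4 to 8 on it. The phenol of unit B emerges free, and the two halves are joined late.
- Against: A4 is a strained, enol-ether-fused cyclobutenone that already holds C2', and no short preparation is evident. A5 requires a complete unit A flavan from a separate asymmetric sequence and carries a labile alkynyl ether. The two stereocentres would be set by two unrelated operations.
- Comparison: structurally it is the more elegant answer for unit B. Mechanistically it is a neutral thermal pericyclic cascade against polar carbanion chemistry. The last two steps are shorter than the chosen end game, but the total count is expected to be higher.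

Alternative 3: The cut is at both O1–C2 bonds.
- Forward key step: the bis(2-vinylphenol) A7 would react with methyl cinnamyl carbonate A8 under a catalyst from [Ir(cod)Cl]2 and a chiral phosphoramidite. Each C8a phenoxide would attack the phenyl-bearing allyl terminus to give the bis[(S)-1-phenylallyl] ether A9. Ring-closing metathesis with a second-generation Grubbs catalyst would give the bis(2H-chromene) A10. One hydrogenation would saturate C3=C4 and remove the benzyl groups to give 22.
- In favour: the stereocentres are set catalytically together with the C–O bond, without an inversion step. Only three operations follow the bis-phenol. In step count the alternative is better than steps 12 to 16 of the chosen plan.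
- Against: both phenoxides are flanked by two ortho substituents and are hindered partners for the allyl–iridium intermediate. Electron-rich 2-vinylphenols polymerise or cyclise easily. In A10 each C2–O bond is allylic and benzylic on a very electron-rich chromene, so ionisation (loss of configuration) and hydrogenolysis in the final hydrogenation are real risks.
- Comparison: structurally it needs the same dialdehyde as 12 and the same O7/O8a differentiation, so it is equal there. Mechanistically, its stereocentre sits in an ionisable allylic ether until the last step. In the chosen plan the C2–O bond is made late on a saturated chain.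

Key step: step 12

Step 1
Reactants: 1 2,4-dihydroxy-6-methoxybenzaldehyde
Product: 2 4-(benzyloxy)-2-hydroxy-6-methoxybenzaldehyde
Conditions: BnBr (1.05 equiv), NaHCO3, KI (cat.), MeCN, 60 °C
Reagents that add atoms: benzyl bromide, BrCc1ccccc1
Why: Williamson etherification; O4 is the more acidic phenol and is free of hydrogen bonding, whereas O2 is held in a chelate with the formyl group, so a weak base and one equivalent of halide should alkylate O4 (future O7) only.

Step 2
Reactants: 2 4-(benzyloxy)-2-hydroxy-6-methoxybenzaldehyde
Product: 3 4-(benzyloxy)-2-hydroxy-3-iodo-6-methoxybenzaldehyde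
Conditions: N-iodosuccinimide (1.05 equiv), CF3CO2H (cat.), MeCN, 0 °C to rt
Reagents that add atoms: N-iodosuccinimide, O=C1CCC(=O)N1I
Why: Electrophilic aromatic iodination; the chelated phenol activates its free ortho carbon C3 (enol-like C2–C3 bond of the hydrogen-bonded salicylaldehyde), which is also less hindered than C5 between two ether groups, so iodine should mark the future C8.

Step 3
Reactants: 3 4-(benzyloxy)-2-hydroxy-3-iodo-6-methoxybenzaldehyde
Product: 4 2-(allyloxy)-4-(benzyloxy)-3-iodo-6-methoxybenzaldehyde
Conditions: allyl bromide, K2CO3, DMF, 50 °C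
Reagents that add atoms: allyl bromide, C=CCBr
Why: Williamson etherification of the chelated phenol (future O8a) under more forcing conditions, now that it is the only OH group; the allyl ether can later be removed with zerovalent palladium without touching the benzyl ether.

Step 4
Reactants: 5 2,4,6-trihydroxybenzaldehyde
Product: 6 4-(allyloxy)-2,6-dihydroxybenzaldehyde
Conditions: allyl bromide (1.0 equiv), NaHCO3, DMF, rt
Reagents that add atoms: allyl bromide, C=CCBr
Why: Williamson etherification; only O4 is para to the formyl group and outside the chelate, so it is the most acidic phenol and should react first with one equivalent of halide; this oxygen becomes O8a'.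

Step 5
Reactants: 6 4-(allyloxy)-2,6-dihydroxybenzaldehyde
Product: 7 4-(allyloxy)-2-(benzyloxy)-6-hydroxybenzaldehyde
Conditions: BnBr (1.0 equiv), K2CO3 (1.0 equiv), acetone, 50 °C
Reagents that add atoms: benzyl bromide, BrCc1ccccc1
Why: Williamson etherification; the two phenols of 6 are equivalent by symmetry, so there is no positional choice, and the phenol that remains after the first alkylation holds the formyl oxygen in a stronger single chelate and should resist a second alkylation at this stoichiometry.

Step 6
Reactants: 4 2-(allyloxy)-4-(benzyloxy)-3-iodo-6-methoxybenzaldehyde; 7 4-(allyloxy)-2-(benzyloxy)-6-hydroxybenzaldehyde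
Product: 10 2-(allyloxy)-3-[4-(allyloxy)-2-(benzyloxy)-6-hydroxybenzyl]-4-(benzyloxy)-6-methoxybenzaldehyde, via masked aryllithium 8 (not isolated), via diaryl carbinol 9 (not isolated)
Conditions: 4, LiN(Me)CH2CH2NMe2, THF, −20 °C; n-BuLi, −78 °C; sodium phenoxide of 7 (7 + NaH, THF), −78 to −30 °C; aq. NH4Cl; crude 9, Et3SiH, CF3CO2H, CH2Cl2, −20 to 0 °C
Reagents that add atoms: none
Why: Known sequence of in situ protection of the formyl group as a lithium α-amino alkoxide, iodine–lithium exchange, 1,2-addition of the aryllithium to the aldehyde of 7, and ionic hydrogenation of the carbinol with Et3SiH/CF3CO2H; the carbinol carbon has four ortho oxygen substituents, one a free phenol, so its cation should form and be reduced far faster than the regenerated formyl group. The carbinol centre of 9 is racemic and is deleted in the same step; the new C8–CH2 bond is fixed by the position of iodine in 4 and of the formyl group in 7.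

Step 7
Reactants: 10 2-(allyloxy)-3-[4-(allyloxy)-2-(benzyloxy)-6-hydroxybenzyl]-4-(benzyloxy)-6-methoxybenzaldehyde
Product: 11 2-(allyloxy)-3-[4-(allyloxy)-2-(benzyloxy)-5-formyl-6-hydroxybenzyl]-4-(benzyloxy)-6-methoxybenzaldehyde
Conditions: MgCl2, Et3N, (CH2O)n, MeCN, reflux; then 1 M HCl
Reagents that add atoms: formaldehyde (from paraformaldehyde), C=O
Why: Casnati–Skattebøl ortho-formylation; the magnesium phenoxide of O5' delivers formaldehyde to its only free ortho carbon C4a', and the benzylic alkoxide is oxidised by a second formaldehyde. The method is ortho-specific and no other free phenol is present, so C8' and the arene of unit A should stay untouched.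

Step 8
Reactants: 11 2-(allyloxy)-3-[4-(allyloxy)-2-(benzyloxy)-5-formyl-6-hydroxybenzyl]-4-(benzyloxy)-6-methoxybenzaldehyde
Product: 12 2-(allyloxy)-3-[4-(allyloxy)-2-(benzyloxy)-5-formyl-6-methoxybenzyl]-4-(benzyloxy)-6-methoxybenzaldehyde
Conditions: MeI, K2CO3, DMF, 40 °C
Reagents that add atoms: iodomethane, CI
Why: Williamson methylation of the chelated phenol O5', the only acidic OH group in 11; this completes the oxygen pattern of unit B.

Step 9
Reactants: 12 2-(allyloxy)-3-[4-(allyloxy)-2-(benzyloxy)-5-formyl-6-methoxybenzyl]-4-(benzyloxy)-6-methoxybenzaldehyde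
Product: 13 {2-(allyloxy)-3-[4-(allyloxy)-2-(benzyloxy)-5-(hydroxymethyl)-6-methoxybenzyl]-4-(benzyloxy)-6-methoxyphenyl}methanol
Conditions: NaBH4, THF–MeOH, 0 °C
Reagents that add atoms: none
Why: Hydride reduction of both aryl aldehydes to benzylic alcohols; ethers and terminal alkenes are inert to NaBH4, and a neutral work-up keeps the acid-sensitive dialkoxybenzyl alcohols intact.

Step 10
Reactants: 13 {2-(allyloxy)-3-[4-(allyloxy)-2-(benzyloxy)-5-(hydroxymethyl)-6-methoxybenzyl]-4-(benzyloxy)-6-methoxyphenyl}methanol
Product: 14 2-(allyloxy)-3-{4-(allyloxy)-2-(benzyloxy)-6-methoxy-5-[(phenylthio)methyl]benzyl}-4-(benzyloxy)-6-methoxy-1-[(phenylthio)methyl]benzene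
Conditions: PhSSPh, n-Bu3P, pyridine, rt
Reagents that add atoms: diphenyl disulfide, c1ccc(SSc2ccccc2)cc1
Why: Phosphine–disulfide thioetherification (Hata reaction); each alcohol is activated as an alkoxyphosphonium ion and displaced by thiophenolate under neutral conditions, which avoids the free dioxygenated benzyl cation or halide that would alkylate the electron-rich arenes.

Step 11
Reactants: 14 2-(allyloxy)-3-{4-(allyloxy)-2-(benzyloxy)-6-methoxy-5-[(phenylthio)methyl]benzyl}-4-(benzyloxy)-6-methoxy-1-[(phenylthio)methyl]benzene
Product: 15 2-(allyloxy)-3-{4-(allyloxy)-2-(benzyloxy)-6-methoxy-5-[(phenylsulfonyl)methyl]benzyl}-4-(benzyloxy)-6-methoxy-1-[(phenylsulfonyl)methyl]benzene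
Conditions: (NH4)6Mo7O24·4H2O (10 mol%), 30% aq. H2O2, EtOH–THF, 0 °C to rt
Reagents that add atoms: hydrogen peroxide, OO
Why: Molybdate-catalysed peroxide oxidation of sulfide to sulfone through a peroxomolybdate; it should be selective for sulfur over the monosubstituted allyl alkenes and the electron-rich arenes, which a peracid could attack.

Step 12
Reactants: 15 2-(allyloxy)-3-{4-(allyloxy)-2-(benzyloxy)-6-methoxy-5-[(phenylsulfonyl)methyl]benzyl}-4-(benzyloxy)-6-methoxy-1-[(phenylsulfonyl)methyl]benzene; 16 (S)-styrene oxide
Product: 18 (1R)-3-{2-(allyloxy)-3-[4-(allyloxy)-2-(benzyloxy)-5-[(3R)-3-hydroxy-3-phenyl-1-(phenylsulfonyl)propyl]-6-methoxybenzyl]-4-(benzyloxy)-6-methoxyphenyl}-1-phenyl-3-(phenylsulfonyl)propan-1-ol (epimers at both sulfonyl-bearing carbons), via dilithio bis-sulfone 17 (not isolated)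
Conditions: n-BuLi (2.1 equiv), THF, −78 °C; 16 (3 equiv), DMPU, −78 °C to rt; aq. NH4Cl
Reagents that add atoms: none
Why: n-BuLi removes one proton next to each sulfonyl group to give the dilithio species 17; these benzylic α-sulfonyl C–H bonds are many pK units more acidic than the diarylmethane bridge or any other C–H bond of 15. Each carbanion then opens 16 by SN2 attack at the unsubstituted CH2 carbon, the closest known reaction type being the opening of terminal epoxides by α-sulfonyl carbanions in γ-hydroxy sulfone synthesis. No ring is closed. The carbinol centres are not created here: the C–O bond at the phenyl-bearing carbon of 16 is never broken, so its configuration is carried over unchanged, and the label changes from S to R only because the CIP ranking changes. The two new stereocentres at the sulfonyl-bearing carbons are uncontrolled, which is irrelevant because both become CH2 in step 13. The selectivity needed is attack at CH2 and not at the benzylic epoxide carbon; the bulk and the stabilised character of the nucleophile, and the absence of any Lewis acid that would give the benzylic C–O bond cationic character, should secure it. DMPU loosens the lithium ion pairs so that the carbanions, each flanked by two ortho ether groups, can react below room temperature, and excess 16 drives the second opening.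

Step 13
Reactants: 18 bis(γ-hydroxy sulfone) from step 12
Product: 19 (1R)-3-{2-(allyloxy)-3-[4-(allyloxy)-2-(benzyloxy)-5-[(3R)-3-hydroxy-3-phenylpropyl]-6-methoxybenzyl]-4-(benzyloxy)-6-methoxyphenyl}-1-phenylpropan-1-ol
Conditions: Mg turnings (excess), MeOH–THF, rt to 50 °C
Reagents that add atoms: none
Why: Reductive desulfonylation by single-electron transfer from magnesium; each benzylic C–S bond fragments to sulfinate and a benzylic radical or anion that methanol protonates. This erases both sulfonyl-bearing stereocentres, so the diastereomers of 18 converge, and it should leave the (R)-carbinols, allyl ethers and benzyl ethers untouched.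

Step 14
Reactants: 19 (1R)-3-{2-(allyloxy)-3-[4-(allyloxy)-2-(benzyloxy)-5-[(3R)-3-hydroxy-3-phenylpropyl]-6-methoxybenzyl]-4-(benzyloxy)-6-methoxyphenyl}-1-phenylpropan-1-ol
Product: 20 (1R)-3-{4-(benzyloxy)-3-[2-(benzyloxy)-4-hydroxy-5-[(3R)-3-hydroxy-3-phenylpropyl]-6-methoxybenzyl]-2-hydroxy-6-methoxyphenyl}-1-phenylpropan-1-ol
Conditions: Pd(PPh3)4 (5 mol%), morpholine, THF, rt
Reagents that add atoms: none
Why: Tsuji–Trost deallylation; zerovalent palladium ionises each allyl aryl ether to a π-allyl complex that morpholine traps. Benzyl ethers and secondary alcohols do not react, so only O8a and O8a' are freed.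

Step 15
Reactants: 20 (1R)-3-{4-(benzyloxy)-3-[2-(benzyloxy)-4-hydroxy-5-[(3R)-3-hydroxy-3-phenylpropyl]-6-methoxybenzyl]-2-hydroxy-6-methoxyphenyl}-1-phenylpropan-1-ol
Product: 21 (2S)-7-(benzyloxy)-8-{[(2S)-7-(benzyloxy)-5-methoxy-2-phenylchroman-6-yl]methyl}-5-methoxy-2-phenylchromane
Conditions: PPh3, DIAD, THF (0.01 M), 0 °C to rt
Reagents that add atoms: none
Why: Twofold intramolecular Mitsunobu etherification; each secondary alcohol is activated as an oxyphosphonium ion and displaced by the neighbouring phenoxide (O8a or O8a') in a 6-exo-tet SN2 reaction with inversion, turning both (R)-carbinols into the (2S) and (2'S) centres. The only free phenols are the two that must react, and the unsubstituted phenyl group gives the benzylic carbon little tendency to ionise.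

Step 16
Reactants: 21 (2S)-7-(benzyloxy)-8-{[(2S)-7-(benzyloxy)-5-methoxy-2-phenylchroman-6-yl]methyl}-5-methoxy-2-phenylchromane
Product: 22 (2S)-8-{[(2S)-7-hydroxy-5-methoxy-2-phenylchroman-6-yl]methyl}-5-methoxy-2-phenylchroman-7-ol (CNP0178097.1)
Conditions: H2 (1 atm), Pd/C, EtOAc–MeOH, rt
Reagents that add atoms: none
Why: Catalytic hydrogenolysis of the two benzyl aryl ethers; under neutral conditions at atmospheric pressure the cyclic secondary C2–O bond of a flavan should be cleaved much more slowly than a primary benzyl aryl ether, and no stereocentre is touched.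

Compound list

1 | 2,4-dihydroxy-6-methoxybenzaldehyde | COc1cc(O)cc(O)c1C=O | starting material
2 | 4-(benzyloxy)-2-hydroxy-6-methoxybenzaldehyde | COc1cc(OCc2ccccc2)cc(O)c1C=O | intermediate
3 | 4-(benzyloxy)-2-hydroxy-3-iodo-6-methoxybenzaldehyde | COc1cc(OCc2ccccc2)c(I)c(O)c1C=O | intermediate
4 | 2-(allyloxy)-4-(benzyloxy)-3-iodo-6-methoxybenzaldehyde | COc1cc(OCc2ccccc2)c(I)c(OCC=C)c1C=O | intermediate
5 | 2,4,6-trihydroxybenzaldehyde | O=Cc1c(O)cc(O)cc1O | starting material
6 | 4-(allyloxy)-2,6-dihydroxybenzaldehyde | O=Cc1c(O)cc(OCC=C)cc1O | intermediate
7 | 4-(allyloxy)-2-(benzyloxy)-6-hydroxybenzaldehyde | O=Cc1c(O)cc(OCC=C)cc1OCc1ccccc1 | intermediate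
8 | masked aryllithium: lithium [2-(allyloxy)-4-(benzyloxy)-3-lithio-6-methoxyphenyl]{[2-(dimethylamino)ethyl](methyl)amino}methanolate | COc1cc(OCc2ccccc2)c([Li])c(OCC=C)c1C(O[Li])N(C)CCN(C)C | intermediate (not isolated)
9 | diaryl carbinol: 2-(allyloxy)-3-{[4-(allyloxy)-2-(benzyloxy)-6-hydroxyphenyl](hydroxy)methyl}-4-(benzyloxy)-6-methoxybenzaldehyde (racemic) | COc1cc(OCc2ccccc2)c(C(O)c2c(OCc3ccccc3)cc(OCC=C)cc2O)c(OCC=C)c1C=O | intermediate (not isolated)
10 | 2-(allyloxy)-3-[4-(allyloxy)-2-(benzyloxy)-6-hydroxybenzyl]-4-(benzyloxy)-6-methoxybenzaldehyde | COc1cc(OCc2ccccc2)c(Cc2c(OCc3ccccc3)cc(OCC=C)cc2O)c(OCC=C)c1C=O | intermediate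
11 | 2-(allyloxy)-3-[4-(allyloxy)-2-(benzyloxy)-5-formyl-6-hydroxybenzyl]-4-(benzyloxy)-6-methoxybenzaldehyde | COc1cc(OCc2ccccc2)c(Cc2c(OCc3ccccc3)cc(OCC=C)c(C=O)c2O)c(OCC=C)c1C=O | intermediate
12 | 2-(allyloxy)-3-[4-(allyloxy)-2-(benzyloxy)-5-formyl-6-methoxybenzyl]-4-(benzyloxy)-6-methoxybenzaldehyde | COc1cc(OCc2ccccc2)c(Cc2c(OCc3ccccc3)cc(OCC=C)c(C=O)c2OC)c(OCC=C)c1C=O | intermediate
13 | {2-(allyloxy)-3-[4-(allyloxy)-2-(benzyloxy)-5-(hydroxymethyl)-6-methoxybenzyl]-4-(benzyloxy)-6-methoxyphenyl}methanol | COc1cc(OCc2ccccc2)c(Cc2c(OCc3ccccc3)cc(OCC=C)c(CO)c2OC)c(OCC=C)c1CO | intermediate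
14 | 2-(allyloxy)-3-{4-(allyloxy)-2-(benzyloxy)-6-methoxy-5-[(phenylthio)methyl]benzyl}-4-(benzyloxy)-6-methoxy-1-[(phenylthio)methyl]benzene | COc1cc(OCc2ccccc2)c(Cc2c(OCc3ccccc3)cc(OCC=C)c(CSc3ccccc3)c2OC)c(OCC=C)c1CSc1ccccc1 | intermediate
15 | 2-(allyloxy)-3-{4-(allyloxy)-2-(benzyloxy)-6-methoxy-5-[(phenylsulfonyl)methyl]benzyl}-4-(benzyloxy)-6-methoxy-1-[(phenylsulfonyl)methyl]benzene (key-step precursor) | COc1cc(OCc2ccccc2)c(Cc2c(OCc3ccccc3)cc(OCC=C)c(CS(=O)(=O)c3ccccc3)c2OC)c(OCC=C)c1CS(=O)(=O)c1ccccc1 | intermediate
16 | (S)-styrene oxide [(2S)-2-phenyloxirane] | C1O[C@H]1c1ccccc1 | starting material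
17 | dilithio bis-sulfone: 15 with one lithium on each sulfonyl-bearing carbon | COc1cc(OCc2ccccc2)c(Cc2c(OCc3ccccc3)cc(OCC=C)c(C([Li])S(=O)(=O)c3ccccc3)c2OC)c(OCC=C)c1C([Li])S(=O)(=O)c1ccccc1 | intermediate (not isolated)
18 | (1R)-3-{2-(allyloxy)-3-[4-(allyloxy)-2-(benzyloxy)-5-[(3R)-3-hydroxy-3-phenyl-1-(phenylsulfonyl)propyl]-6-methoxybenzyl]-4-(benzyloxy)-6-methoxyphenyl}-1-phenyl-3-(phenylsulfonyl)propan-1-ol, epimers at both sulfonyl-bearing carbons (key-step product) | COc1cc(OCc2ccccc2)c(Cc2c(OCc3ccccc3)cc(OCC=C)c(C(S(=O)(=O)c3ccccc3)C[C@H](c3ccccc3)O)c2OC)c(OCC=C)c1C(S(=O)(=O)c1ccccc1)C[C@H](c1ccccc1)O | intermediate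
19 | (1R)-3-{2-(allyloxy)-3-[4-(allyloxy)-2-(benzyloxy)-5-[(3R)-3-hydroxy-3-phenylpropyl]-6-methoxybenzyl]-4-(benzyloxy)-6-methoxyphenyl}-1-phenylpropan-1-ol | COc1cc(OCc2ccccc2)c(Cc2c(OCc3ccccc3)cc(OCC=C)c(CC[C@H](c3ccccc3)O)c2OC)c(OCC=C)c1CC[C@H](c1ccccc1)O | intermediate
20 | (1R)-3-{4-(benzyloxy)-3-[2-(benzyloxy)-4-hydroxy-5-[(3R)-3-hydroxy-3-phenylpropyl]-6-methoxybenzyl]-2-hydroxy-6-methoxyphenyl}-1-phenylpropan-1-ol | COc1cc(OCc2ccccc2)c(Cc2c(OCc3ccccc3)cc(O)c(CC[C@H](c3ccccc3)O)c2OC)c(O)c1CC[C@H](c1ccccc1)O | intermediate
21 | (2S)-7-(benzyloxy)-8-{[(2S)-7-(benzyloxy)-5-methoxy-2-phenylchroman-6-yl]methyl}-5-methoxy-2-phenylchromane | COc1cc(OCc2ccccc2)c(Cc2c(OCc3ccccc3)cc3c(c2OC)CC[C@@H](c2ccccc2)O3)c2c1CC[C@@H](c1ccccc1)O2 | intermediate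
22 | (2S)-8-{[(2S)-7-hydroxy-5-methoxy-2-phenylchroman-6-yl]methyl}-5-methoxy-2-phenylchroman-7-ol (CNP0178097.1) | COc1cc(O)c(Cc2c(O)cc3c(c2OC)CC[C@@H](c2ccccc2)O3)c2c1CC[C@@H](c1ccccc1)O2 | target

Total step count: 16. Longest linear sequence: 14 (steps 1 to 3 and 6 to 16; steps 4 and 5 form the short branch that joins at step 6).

Least certain steps

Step 12 (key step). The most likely failure is incomplete twofold opening, because each carbanion sits between two ortho ether groups. The second risk is partial attack at the benzylic carbon of 16, which would give a branched, wrongly connected arm. The fallback sets out from 12 and returns at 19. Claisen–Schmidt condensation of 12 with acetophenone (KOH, EtOH) should give the (E,E)-bis-chalcone F1. Conjugate reduction with [(Ph3P)CuH]6, which leaves allyl and benzyl ethers alone, should give the saturated diketone F2. Corey–Bakshi–Shibata reduction of both ketones with the (S)-oxazaborolidine and BH3·SMe2 should give the (R,R)-diol 19. This sets the stereocentres by catalyst control and not from the chiral pool.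

Step 6. Three things may go wrong:
- incomplete masking of the formyl group, so that the aryllithium adds to a second molecule of 4;
- cyclisation of the aryllithium onto its own ortho allyl ether on warming;
- partial reduction of the regenerated formyl group during the ionic hydrogenation.

The fallback sets out from 4 and returns at 10. Compound 4 is converted into the dimethyl acetal F3 (HC(OMe)3, MeOH, cat. pyridinium p-toluenesulfonate). Iodine–magnesium exchange with i-PrMgCl·LiCl gives an arylmagnesium reagent that does not add to an allyl ether. Addition to the magnesium phenoxide of 7 gives the carbinol acetal F4. Dilute aqueous acid hydrolyses the acetal to 9, which is then purified and reduced with Et3SiH/CF3CO2H at −40 °C to 10. The aldehyde is thus protected in a separate step and the carbon nucleophile is changed from lithium to magnesium.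

Step 2. The most likely failure is poor site selectivity: iodination at C5, para to the phenol, would compete with C3 and would end in a 6,6'-linked dimer. The fallback sets out from 2 and returns at 3. O2 is protected as the methoxymethyl ether F5 (MOMCl, i-Pr2NEt). The formyl group is masked in situ as its lithium α-amino alkoxide and the ring is lithiated with n-BuLi. The methoxymethoxy group directs the metal to C3 (directed ortho-metalation), and an I2 quench gives the iodide F6. HCl in MeOH removes the methoxymethyl group to give 3. Site selectivity then rests on coordination and not on electronic bias.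

Step 15. The most likely failures are partial ionisation of the activated benzylic oxyphosphonium ion (erosion of configuration at C2 or C2'), elimination to a styrene, or intermolecular ether formation. The fallback sets out from 19 and returns at 21. Both carbinols are mesylated at low temperature (MsCl, Et3N, CH2Cl2, −30 °C) to give, with retention, the bis-mesylate F7. Treatment with Pd(PPh3)4 and K2CO3 in MeOH cleaves the allyl ethers, and each phenoxide displaces the neighbouring mesylate by intramolecular SN2 reaction with inversion to give 21. Activation of the alcohol and release of the nucleophile are thus separated, and no phosphonium intermediate is involved.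

Further compounds

F1 | step 12 | (E,E)-bis-chalcone: 12 with each formyl group converted into CH=CH–C(=O)Ph | COc1cc(OCc2ccccc2)c(Cc2c(OCc3ccccc3)cc(OCC=C)c(/C=C/C(=O)c3ccccc3)c2OC)c(OCC=C)c1/C=C/C(=O)c1ccccc1
F2 | step 12 | saturated diketone: 12 with each formyl group converted into CH2CH2C(=O)Ph | COc1cc(OCc2ccccc2)c(Cc2c(OCc3ccccc3)cc(OCC=C)c(CCC(=O)c3ccccc3)c2OC)c(OCC=C)c1CCC(=O)c1ccccc1
F3 | step 6 | dimethyl acetal of 4: 2-(allyloxy)-4-(benzyloxy)-1-(dimethoxymethyl)-3-iodo-6-methoxybenzene | COc1cc(OCc2ccccc2)c(I)c(OCC=C)c1C(OC)OC
F4 | step 6 | carbinol acetal: dimethyl acetal of 9 (racemic) | COc1cc(OCc2ccccc2)c(C(O)c2c(OCc3ccccc3)cc(OCC=C)cc2O)c(OCC=C)c1C(OC)OC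
F5 | step 2 | 4-(benzyloxy)-6-methoxy-2-(methoxymethoxy)benzaldehyde | COCOc1cc(OCc2ccccc2)cc(OC)c1C=O
F6 | step 2 | 4-(benzyloxy)-3-iodo-6-methoxy-2-(methoxymethoxy)benzaldehyde | COCOc1c(I)c(OCc2ccccc2)cc(OC)c1C=O
F7 | step 15 | bis-mesylate of 19, both carbinol carbons R | COc1cc(OCc2ccccc2)c(Cc2c(OCc3ccccc3)cc(OCC=C)c(CC[C@H](c3ccccc3)OS(C)(=O)=O)c2OC)c(OCC=C)c1CC[C@H](c1ccccc1)OS(C)(=O)=O
A1 | alternative 1 | methylene-bridged bis-chromone, 5,5'-dimethoxy-7,7'-bis(methoxymethoxy), bridged C8 to C6' | COc1cc(OCOC)c(Cc2c(OCOC)cc3occc(=O)c3c2OC)c2occc(=O)c12
A2 | alternative 1 | phenylboronic acid | OB(O)c1ccccc1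
A3 | alternative 1 | (2S,2'S)-bis-flavanone, MOM-protected | COc1cc(OCOC)c(Cc2c(OCOC)cc3c(c2OC)C(=O)C[C@@H](c2ccccc2)O3)c2c1C(=O)C[C@@H](c1ccccc1)O2
A4 | alternative 2 | (3S)-3-phenyl-2-oxabicyclo[4.2.0]oct-1(6)-en-7-one | O=C1CC2=C1CC[C@@H](c1ccccc1)O2
A5 | alternative 2 | (2S)-7-(benzyloxy)-5-methoxy-8-(3-methoxyprop-2-yn-1-yl)-2-phenylchromane | COc1cc(OCc2ccccc2)c(CC#COC)c2c1CC[C@@H](c1ccccc1)O2
A6 | alternative 2 | 7-O-benzyl derivative of 22 (unit A benzylated, unit B phenol free) | COc1cc(OCc2ccccc2)c(Cc2c(O)cc3c(c2OC)CC[C@@H](c2ccccc2)O3)c2c1CC[C@@H](c1ccccc1)O2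
A7 | alternative 3 | bis(2-vinylphenol), 7,7'-di-O-benzyl, phenols at C8a and C8a' | COc1cc(OCc2ccccc2)c(Cc2c(OCc3ccccc3)cc(O)c(C=C)c2OC)c(O)c1C=C
A8 | alternative 3 | methyl cinnamyl carbonate [(E)-3-phenylprop-2-en-1-yl methyl carbonate] | COC(=O)OC/C=C/c1ccccc1
A9 | alternative 3 | bis[(S)-1-phenylallyl] aryl ether | COc1cc(OCc2ccccc2)c(Cc2c(OCc3ccccc3)cc(O[C@H](c3ccccc3)C=C)c(C=C)c2OC)c(O[C@H](c2ccccc2)C=C)c1C=C
A10 | alternative 3 | (2S,2'S)-bis(2H-chromene), 7,7'-di-O-benzyl | COc1cc(OCc2ccccc2)c(Cc2c(OCc3ccccc3)cc3c(c2OC)C=C[C@@H](c2ccccc2)O3)c2c1C=C[C@@H](c1ccccc1)O2
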